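**Plan**

- Locants follow naphthalene-2-carbaldehyde numbering: CHO on C2, OH on C3, aryl on C4, OMe on C5, OH on C6; ring A is C1–C4, ring B is C5–C8.
- The retrosynthesis cuts, in order: the O6–Si bond of a protecting group, the biaryl bond C4–C1' (giving naphthol 9 and veratrole 10), the C5–OMe bond, and the C2–CHO bond, ending at C2v-symmetric naphthalene-2,7-diol 1.
- Enabling feature: C4 is the α carbon of ring A ortho to the C3 hydroxyl, where a 2-naphthoxyl radical has its largest ring spin density. The aryl ring is attached through the carbon para to a methoxy group, the nucleophilic site of veratrole. The biaryl bond can therefore be made from two C–H bonds by anodic oxidation.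
- Forward: both rings are bought in 1. One directed lithiation/formylation breaks the symmetry, oxidative methoxylation/reduction puts OMe on C5 next to the non-chelated hydroxyl, O6 is silylated, the anodic naphthol–arene cross-coupling joins 9 and 10, and desilylation gives the target.
- Stereochemistry: the target has no stereocentre and the aryl ring has no ortho substituent, so nothing has to be set.

Key step: step 6

Remark: the biaryl axis is taken as freely rotating, in line with the target SMILES, which specifies no axial configuration.

**Route**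

Step 1
Reactants: 1 naphthalene-2,7-diol
Product: 2 2,7-bis(methoxymethoxy)naphthalene
Conditions: NaH (2.4 equiv), THF/DMF, 0 °C; MOMCl (2.4 equiv), 0 °C to rt
Reagents that add atoms: chloromethyl methyl ether (MOMCl), COCCl
Why: Williamson-type O-alkylation of the bis-naphtholate installs two equivalent directing groups for step 2 and keeps the molecule symmetric.

Step 2
Reactants: 2 2,7-bis(methoxymethoxy)naphthalene
Product: 5 3,6-bis(methoxymethoxy)naphthalene-2-carbaldehyde, via aryllithium 3 (not isolated), via lithium hemiaminolate 4 (not isolated)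
Conditions: n-BuLi (1.1 equiv), TMEDA (1.1 equiv), Et2O, 0 °C to rt; DMF (2 equiv), −78 °C to rt; H2O
Reagents that add atoms: N,N-dimethylformamide, CN(C)C=O
Why: Directed ortho-metalation, in which an OMOM group on a naphthalene β carbon directs lithiation to the neighbouring β position (as in 2-naphthol and BINOL MOM ethers), followed by formylation with DMF; the two sites are equivalent, so one equivalent of base should desymmetrize 2, and the electron-rich aryllithium should resist a second deprotonation.

Step 3
Reactants: 5 3,6-bis(methoxymethoxy)naphthalene-2-carbaldehyde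
Product: 6 3,6-dihydroxynaphthalene-2-carbaldehyde
Conditions: HCl (3 M in MeOH), 50 °C; aqueous work-up
Reagents that add atoms: none
Why: Acid-catalysed methanolysis of the two MOM acetals; the aldehyde is regenerated from any dimethyl acetal on aqueous work-up.

Step 4
Reactants: 6 3,6-dihydroxynaphthalene-2-carbaldehyde
Product: 8 3,6-dihydroxy-5-methoxynaphthalene-2-carbaldehyde, via quinone monoketal 7 (not isolated)
Conditions: PhI(OAc)2 (2.1 equiv), MeOH, 0 °C; then Zn dust, AcOH, 0 °C to rt
Reagents that add atoms: methanol, CO
Why: PhI(OAc)2 should engage the C6 hydroxyl, which is not tied into the hydrogen bond to the formyl group, and methanol should enter twice at C5, the α carbon next to that oxygen (oxidative dearomatization of 2-naphthols to 1,1-dimethoxy ketones), after which zinc cleaves one C–OMe bond of the α,α-dimethoxy ketone with aromatization as driving force (reductive cleavage of α-alkoxy ketones).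

Step 5
Reactants: 8 3,6-dihydroxy-5-methoxynaphthalene-2-carbaldehyde
Product: 9 3-hydroxy-5-methoxy-6-[(triisopropylsilyl)oxy]naphthalene-2-carbaldehyde
Conditions: TIPSCl (1.05 equiv), imidazole (2.2 equiv), DMF, 0 °C to rt
Reagents that add atoms: chlorotriisopropylsilane (TIPSCl), CC(C)[Si](Cl)(C(C)C)C(C)C
Why: Imidazole-promoted silylation of a phenol; the C3 hydroxyl sits in a six-membered hydrogen bond to the aldehyde and should react much more slowly than the C6 hydroxyl, the selectivity pattern known from dihydroxybenzaldehydes.

Step 6
Reactants: 9 3-hydroxy-5-methoxy-6-[(triisopropylsilyl)oxy]naphthalene-2-carbaldehyde; 10 veratrole (1,2-dimethoxybenzene, 3 equiv)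
Product: 11 4-(3,4-dimethoxyphenyl)-3-hydroxy-5-methoxy-6-[(triisopropylsilyl)oxy]naphthalene-2-carbaldehyde
Conditions: undivided cell, boron-doped diamond anode and cathode, constant current (5 mA cm−2, 2.2 F mol−1), Bu3MeN+ MeOSO3− (0.1 M), HFIP/MeOH (9:1), 50 °C
Reagents that add atoms: none
Why: Proton-coupled anodic oxidation should turn the only free O–H of 9 into the C3 naphthoxyl radical, whose ring spin density is largest at C4; veratrole, present in excess, attacks C4 through its carbon para to a methoxy group, and a second electron transfer with loss of a proton rearomatizes both rings while protons are reduced to H2 at the cathode. The closest known reaction type is the anodic dehydrogenative cross-coupling of phenols and 2-naphthols with methoxyarenes in HFIP, where hydrogen bonding of the solvent to the phenol and its radical disfavours homo-coupling. No ring is closed and no stereocentre is formed; the new axis carries an aryl ring without ortho substituents and is not expected to be configurationally stable. The step needs cross- over homo-coupling, C4 over C7, and a single arylation: the silyl ether on O6 prevents an O6 radical (which would place spin at C5 and C7), C5 is blocked by OMe, a homo-dimer of 9 would have two peri-methoxy groups flanking the new bond, and the twisted product 11 should be harder to oxidize than 9. Should veratrole be oxidized first, attack of the nucleophilic C4 of 9 on the veratrole radical cation would form the same bond.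

Step 7
Reactants: 11 4-(3,4-dimethoxyphenyl)-3-hydroxy-5-methoxy-6-[(triisopropylsilyl)oxy]naphthalene-2-carbaldehyde
Product: 12 vitrofolal B, 4-(3,4-dimethoxyphenyl)-3,6-dihydroxy-5-methoxynaphthalene-2-carbaldehyde
Conditions: Bu4NF (1.1 equiv), AcOH (1.2 equiv), THF, 0 °C
Reagents that add atoms: none
Why: Fluoride-induced cleavage of the aryl silyl ether, driven by Si–F bond formation; acetic acid buffers the phenoxide so that the aldehyde and the electron-rich naphthol are not exposed to base.

**Compound list**

1 | naphthalene-2,7-diol | Oc1ccc2ccc(O)cc2c1 | starting material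
2 | 2,7-bis(methoxymethoxy)naphthalene | COCOc1ccc2ccc(OCOC)cc2c1 | intermediate
3 | [3,6-bis(methoxymethoxy)naphthalen-2-yl]lithium (not isolated) | COCOc1ccc2cc([Li])c(OCOC)cc2c1 | intermediate
4 | lithium [3,6-bis(methoxymethoxy)naphthalen-2-yl](dimethylamino)methanolate, racemic (not isolated) | COCOc1ccc2cc(C(O[Li])N(C)C)c(OCOC)cc2c1 | intermediate
5 | 3,6-bis(methoxymethoxy)naphthalene-2-carbaldehyde | O=Cc1cc2ccc(OCOC)cc2cc1OCOC | intermediate
6 | 3,6-dihydroxynaphthalene-2-carbaldehyde | O=Cc1cc2ccc(O)cc2cc1O | intermediate
7 | 3-hydroxy-5,5-dimethoxy-6-oxo-5,6-dihydronaphthalene-2-carbaldehyde (not isolated) | O=Cc1cc2C=CC(=O)C(OC)(OC)c2cc1O | intermediate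
8 | 3,6-dihydroxy-5-methoxynaphthalene-2-carbaldehyde | O=Cc1cc2ccc(O)c(OC)c2cc1O | intermediate
9 | 3-hydroxy-5-methoxy-6-[(triisopropylsilyl)oxy]naphthalene-2-carbaldehyde | O=Cc1cc2ccc(O[Si](C(C)C)(C(C)C)C(C)C)c(OC)c2cc1O | intermediate
10 | veratrole (1,2-dimethoxybenzene) | COc1ccccc1OC | starting material
11 | 4-(3,4-dimethoxyphenyl)-3-hydroxy-5-methoxy-6-[(triisopropylsilyl)oxy]naphthalene-2-carbaldehyde | COc1ccc(-c2c(O)c(C=O)cc3ccc(O[Si](C(C)C)(C(C)C)C(C)C)c(OC)c23)cc1OC | intermediate
12 | vitrofolal B, 4-(3,4-dimethoxyphenyl)-3,6-dihydroxy-5-methoxynaphthalene-2-carbaldehyde | COc1ccc(-c2c(O)c(C=O)cc3ccc(O)c(OC)c23)cc1OC | target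

**Count and risks**

Total step count: 7. Longest linear sequence: 7 steps (1 to 12); veratrole 10 is bought.

Steps most likely to fail:

1. Step 6. Veratrole may be oxidized at the anode in competition with 9 and oligomerize, the product may be oxidized further, or arylation may drift to C7, so that little cross-coupled biaryl forms. Fallback, from 9 back to 11: bromination with NBS in MeCN at 0 °C, ortho to the C3 hydroxyl, should give 4-bromo-3-hydroxy-5-methoxy-6-[(triisopropylsilyl)oxy]naphthalene-2-carbaldehyde F1. Suzuki–Miyaura coupling of F1 with commercial (3,4-dimethoxyphenyl)boronic acid (Pd(OAc)2, SPhos, K3PO4, toluene/H2O, 80 °C) returns to the route at 11.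

2. Step 4. Oxidation may be unselective or excessive (attack at the chelated ring A phenol, quinone formation), or ketal 7 may hydrolyse to the ortho-quinone before reduction, which would end in loss of the methyl ether. Fallback, from 6 back to 8: Br2 (1 equiv) in AcOH at rt should brominate the α position C5 next to the non-chelated hydroxyl and give 5-bromo-3,6-dihydroxynaphthalene-2-carbaldehyde F2. Copper-mediated substitution of bromide by methoxide (NaOMe, CuCl, DMF/MeOH, 110 °C, the reaction type that converts 5-bromovanillin into syringaldehyde) returns to the route at 8.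

3. Step 2. A second lithiation at the equivalent site of the other ring may compete, so that bis-formylated material and unreacted 2 accompany 5 and the desymmetrization is poor. Fallback, from 1 back to 6, replacing steps 1 to 3:
   - Monosilylation of 1 (TIPSCl, 1 equiv, imidazole, DMF; unreacted 1 recycled) should give 7-[(triisopropylsilyl)oxy]naphthalen-2-ol F3.
   - NaH/MOMCl gives triisopropyl{[7-(methoxymethoxy)naphthalen-2-yl]oxy}silane F4.
   - The bulky silyl ether does not direct lithiation, so n-BuLi/TMEDA in Et2O can metalate only next to the single OMOM group, giving {3-(methoxymethoxy)-6-[(triisopropylsilyl)oxy]naphthalen-2-yl}lithium F5.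
   - DMF adds to give lithium (dimethylamino){3-(methoxymethoxy)-6-[(triisopropylsilyl)oxy]naphthalen-2-yl}methanolate F6, which collapses on aqueous work-up to 3-(methoxymethoxy)-6-[(triisopropylsilyl)oxy]naphthalene-2-carbaldehyde F7.
   - HCl in MeOH removes the MOM group to give 3-hydroxy-6-[(triisopropylsilyl)oxy]naphthalene-2-carbaldehyde F8, and Bu4NF/AcOH in THF then returns to the route at 6.

**Further compounds**

F1 | step 6 | 4-bromo-3-hydroxy-5-methoxy-6-[(triisopropylsilyl)oxy]naphthalene-2-carbaldehyde | O=Cc1cc2ccc(O[Si](C(C)C)(C(C)C)C(C)C)c(OC)c2c(Br)c1O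
F2 | step 4 | 5-bromo-3,6-dihydroxynaphthalene-2-carbaldehyde | O=Cc1cc2ccc(O)c(Br)c2cc1O
F3 | step 2 | 7-[(triisopropylsilyl)oxy]naphthalen-2-ol | CC(C)[Si](Oc1ccc2ccc(O)cc2c1)(C(C)C)C(C)C
F4 | step 2 | triisopropyl{[7-(methoxymethoxy)naphthalen-2-yl]oxy}silane | COCOc1ccc2ccc(O[Si](C(C)C)(C(C)C)C(C)C)cc2c1
F5 | step 2 | {3-(methoxymethoxy)-6-[(triisopropylsilyl)oxy]naphthalen-2-yl}lithium | COCOc1cc2cc(O[Si](C(C)C)(C(C)C)C(C)C)ccc2cc1[Li]
F6 | step 2 | lithium (dimethylamino){3-(methoxymethoxy)-6-[(triisopropylsilyl)oxy]naphthalen-2-yl}methanolate, racemic | COCOc1cc2cc(O[Si](C(C)C)(C(C)C)C(C)C)ccc2cc1C(O[Li])N(C)C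
F7 | step 2 | 3-(methoxymethoxy)-6-[(triisopropylsilyl)oxy]naphthalene-2-carbaldehyde | COCOc1cc2cc(O[Si](C(C)C)(C(C)C)C(C)C)ccc2cc1C=O
F8 | step 2 | 3-hydroxy-6-[(triisopropylsilyl)oxy]naphthalene-2-carbaldehyde | O=Cc1cc2ccc(O[Si](C(C)C)(C(C)C)C(C)C)cc2cc1O
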